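## Retrosynthetic overview

1. Target ⇒ fluoride removal of two aryl silyl ethers and one O,O-silylene; both Z-alkenes ⇒ twofold semihydrogenation of a bis(ynoate).
2. Bis(ynoate) ⇒ twofold esterification of a terphenyl catechol (other catechol pair held as a di-tert-butylsilylene) with (4S,5S)-4,5-epoxyhex-2-ynoic acid.
3. Key C3–C4 bond of that acid ⇒ lithiated methyl propiolate (a β-acyl vinyl anion, d3 donor) + (R)-2-chloropropanal; the anti-chlorohydrin then closes to the trans-oxirane (the only rings built, before esterification).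
4. Catechol ⇒ ortho-quinone tautomer of a 2,5-diaryl-3,6-dihydroxy-1,4-benzoquinone locked by O,O-silylene bridging (temporary dioxasilole ring), then reduced.
5. Terphenylquinone ⇒ double Suzuki coupling of 2,5-dibromo-3,6-dimethoxy-1,4-benzoquinone (from bromanil); all three six-membered rings are bought preformed.

Assumption: the four purchased building blocks are commercial, the chiral one in ≥97 % ee; compound numbers follow the forward route.

## Route

Step 1
Reactants: 1 methyl (2R)-2-chloropropanoate
Product: 2 (2R)-2-chloropropanal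
Conditions: i-Bu2AlH (1.05 equiv), Et2O, −78 °C, 1 h; Na2SO4·10H2O, −78 → 0 °C, filter; 4 Å MS; cold Et2O solution used at once
Reagents that add atoms: none
Why: Partial ester reduction with i-Bu2AlH stops at the aldehyde because the chlorine-stabilised aluminium hemiacetal survives at −78 °C; the C2 stereocentre comes from the chiral pool and is not touched (no base, low temperature).

Step 2
Reactants: 2 (2R)-2-chloropropanal; 3 methyl propiolate
Product: 5 methyl (4S,5R)-5-chloro-4-hydroxyhex-2-ynoate, via lithiated methyl propiolate 4 (not isolated)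
Conditions: 3 (1.3 equiv), LiN(SiMe3)2 (1.3 equiv), THF, −78 °C, 30 min; then 2 in Et2O, −78 °C, 1 h; AcOH/THF quench at −78 °C
Reagents that add atoms: none
Why: Reversed-polarity acetylide addition: lithiated methyl propiolate is a β-acyl vinyl anion (homoenolate-type d3) equivalent, so C3, an acceptor carbon in the final enoate, attacks the equally electrophilic aldehyde carbon C4; Cornforth (polar Felkin–Anh) addition anti to the C–Cl dipole sets C4 as S (1,2-anti, expected dr about 10:1, minor isomer removed by chromatography), C5 coming from 1.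

Step 3
Reactants: 5 methyl (4S,5R)-5-chloro-4-hydroxyhex-2-ynoate
Product: 7 3-[(2S,3S)-3-methyloxiran-2-yl]prop-2-ynoic acid, via lithium epoxy-ynoate 6 (not isolated)
Conditions: LiOH (3 equiv), THF/H2O (3:1), 0 °C → rt, 2 h; then aq KHSO4 to pH 2, 0 °C, fast EtOAc extraction; used at once
Reagents that add atoms: lithium hydroxide, [Li+].[OH-]
Why: Ester saponification combined with intramolecular Williamson (SN2) ring closure: the C4 alkoxide displaces chloride at C5 with inversion (5R to 5S) while C4 is retained, so the anti-chlorohydrin gives only the trans-(4S,5S)-oxirane.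

Step 4
Reactants: 8 bromanil (2,3,5,6-tetrabromo-1,4-benzoquinone)
Product: 9 2,5-dibromo-3,6-dimethoxy-1,4-benzoquinone
Conditions: NaOMe (2.05 equiv), MeOH, 0 °C → rt
Reagents that add atoms: sodium methoxide, [Na+].[O-]C
Why: Twofold addition–elimination (vinylogous nucleophilic acyl substitution) by methoxide; the first methoxy group deactivates its own enone unit so the second enters the other one, giving the known 2,5-dibromo-3,6-dimethoxy pattern; no stereocentre involved.

Step 5
Reactants: 9 2,5-dibromo-3,6-dimethoxy-1,4-benzoquinone; 10 {4-[(tert-butyldimethylsilyl)oxy]phenyl}boronic acid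
Product: 11 2,5-bis{4-[(tert-butyldimethylsilyl)oxy]phenyl}-3,6-dimethoxy-1,4-benzoquinone
Conditions: 10 (2.5 equiv), PdCl2(dppf) (5 mol %), K3PO4 (4 equiv), 1,4-dioxane/H2O (20:1), 85 °C
Reagents that add atoms: none
Why: Twofold Suzuki–Miyaura coupling: the C–Br bonds are vinylogous acyl bromides that add readily to zerovalent palladium, and mild phosphate base spares the methoxyquinone and the aryl silyl ethers; no stereocentre involved.

Step 6
Reactants: 11 2,5-bis{4-[(tert-butyldimethylsilyl)oxy]phenyl}-3,6-dimethoxy-1,4-benzoquinone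
Product: 12 2,5-bis{4-[(tert-butyldimethylsilyl)oxy]phenyl}-3,6-dihydroxy-1,4-benzoquinone
Conditions: BCl3 (3 equiv), CH2Cl2, −78 → −20 °C; H2O quench
Reagents that add atoms: none
Why: Lewis-acid ether cleavage: BCl3 chelates each methoxy oxygen with its neighbouring quinone carbonyl and chloride removes the methyl group by SN2, while the unchelated, hindered aryl silyl ethers survive at low temperature; no stereocentre involved.

Step 7
Reactants: 12 2,5-bis{4-[(tert-butyldimethylsilyl)oxy]phenyl}-3,6-dihydroxy-1,4-benzoquinone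
Product: 14 2,2-di-tert-butyl-4,7-bis{4-[(tert-butyldimethylsilyl)oxy]phenyl}-1,3,2-benzodioxasilole-5,6-diol, via silylene ortho-quinone 13 (not isolated)
Conditions: t-Bu2Si(OTf)2 (1.05 equiv), 2,6-lutidine (2.5 equiv), CH2Cl2 (0.01 M), −40 → 0 °C; then aq Na2S2O4, 0 °C, 5 min, Ar
Reagents that add atoms: di-tert-butylsilyl bis(trifluoromethanesulfonate), CC(C)(C)[Si](OS(=O)(=O)C(F)(F)F)(OS(=O)(=O)C(F)(F)F)C(C)(C)C
Why: Proposed new method: after O-silylation of one vinylogous-acid OH the remaining Si–OTf can reach only the adjacent ring oxygen (the carbonyl oxygen of the second, deprotonated vinylogous carboxylate), so five-membered ring closure locks the ortho-quinone tautomer 13, which has no acidic OH left for a second silylene, and dithionite reduces it to the catechol; closest known reactions are di-tert-butylsilylene protection of catechols and 1,2-diols with this reagent and the trapping of 2,5-dihydroxy-1,4-benzoquinones as their ortho-quinone tautomer by 1,2-diamines (phenazine formation).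

Step 8
Reactants: 14 2,2-di-tert-butyl-4,7-bis{4-[(tert-butyldimethylsilyl)oxy]phenyl}-1,3,2-benzodioxasilole-5,6-diol; 7 3-[(2S,3S)-3-methyloxiran-2-yl]prop-2-ynoic acid
Product: 15 2,2-di-tert-butyl-4,7-bis{4-[(tert-butyldimethylsilyl)oxy]phenyl}-1,3,2-benzodioxasilole-5,6-diyl bis{3-[(2S,3S)-3-methyloxiran-2-yl]prop-2-ynoate}
Conditions: 7 (2.4 equiv), DCC (2.5 equiv), DMAP (0.1 equiv), CH2Cl2, −10 °C → rt, Ar
Reagents that add atoms: none
Why: Steglich esterification (carbodiimide activation, DMAP acyl transfer) of the two catechol hydroxyls, the only free OH groups in 14; neutral conditions leave the alkynyl oxiranes and silyl groups intact and no stereocentre is touched.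

Step 9
Reactants: 15 bis(ynoate)
Product: 16 2,2-di-tert-butyl-4,7-bis{4-[(tert-butyldimethylsilyl)oxy]phenyl}-1,3,2-benzodioxasilole-5,6-diyl bis{(2Z)-3-[(2S,3S)-3-methyloxiran-2-yl]prop-2-enoate}
Conditions: H2 (1 atm), Pd/CaCO3 poisoned with Pb(OAc)2 (Lindlar), quinoline, EtOAc, rt, stopped after 2.0 equiv H2
Reagents that add atoms: none
Why: Lindlar semihydrogenation: syn delivery of H2 on poisoned palladium gives both (Z)-enoates, the conjugated ynoates reducing faster than the resulting alkenes; the oxirane stereocentres are unaffected.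

Step 10
Reactants: 16 bis[(Z)-enoate]
Product: 17 4,4'',5',6'-tetrahydroxy-[1,1':4',1''-terphenyl]-2',3'-diyl bis{(2Z)-3-[(2S,3S)-3-methyloxiran-2-yl]prop-2-enoate} (target)
Conditions: Bu4NF (4.5 equiv), AcOH (5 equiv), THF, 0 °C, 1 h; pH 6 buffer work-up
Reagents that add atoms: none
Why: Fluoride-driven Si–O cleavage (desilylation) of the two aryl silyl ethers and the silylene; acetic acid buffering keeps phenoxide basicity low so the aryl Z-enoates neither migrate nor hydrolyse and the vinyl oxiranes are not opened; no stereocentre is touched.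

## Compound list

1 | methyl (2R)-2-chloropropanoate | C[C@@H](Cl)C(=O)OC | starting material
2 | (2R)-2-chloropropanal | C[C@@H](Cl)C=O | intermediate
3 | methyl propiolate (methyl prop-2-ynoate) | C#CC(=O)OC | starting material
4 | methyl 3-lithioprop-2-ynoate (lithiated methyl propiolate) | [Li]C#CC(=O)OC | intermediate
5 | methyl (4S,5R)-5-chloro-4-hydroxyhex-2-ynoate | C[C@@H](Cl)[C@@H](O)C#CC(=O)OC | intermediate
6 | lithium 3-[(2S,3S)-3-methyloxiran-2-yl]prop-2-ynoate | C[C@@H]1O[C@H]1C#CC(=O)[O-].[Li+] | intermediate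
7 | 3-[(2S,3S)-3-methyloxiran-2-yl]prop-2-ynoic acid ((4S,5S)-4,5-epoxyhex-2-ynoic acid) | C[C@@H]1O[C@H]1C#CC(=O)O | intermediate
8 | bromanil (2,3,5,6-tetrabromo-1,4-benzoquinone) | O=C1C(Br)=C(Br)C(=O)C(Br)=C1Br | starting material
9 | 2,5-dibromo-3,6-dimethoxy-1,4-benzoquinone | COC1=C(Br)C(=O)C(OC)=C(Br)C1=O | intermediate
10 | {4-[(tert-butyldimethylsilyl)oxy]phenyl}boronic acid | CC(C)(C)[Si](C)(C)Oc1ccc(cc1)B(O)O | starting material
11 | 2,5-bis{4-[(tert-butyldimethylsilyl)oxy]phenyl}-3,6-dimethoxy-1,4-benzoquinone | COC1=C(c2ccc(O[Si](C)(C)C(C)(C)C)cc2)C(=O)C(OC)=C(c2ccc(O[Si](C)(C)C(C)(C)C)cc2)C1=O | intermediate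
12 | 2,5-bis{4-[(tert-butyldimethylsilyl)oxy]phenyl}-3,6-dihydroxy-1,4-benzoquinone | O=C1C(O)=C(c2ccc(O[Si](C)(C)C(C)(C)C)cc2)C(=O)C(O)=C1c1ccc(O[Si](C)(C)C(C)(C)C)cc1 | intermediate
13 | 2,2-di-tert-butyl-4,7-bis{4-[(tert-butyldimethylsilyl)oxy]phenyl}-1,3,2-benzodioxasilole-5,6-dione | O=C1C(=O)C(c2ccc(O[Si](C)(C)C(C)(C)C)cc2)=C2O[Si](C(C)(C)C)(C(C)(C)C)OC2=C1c1ccc(O[Si](C)(C)C(C)(C)C)cc1 | intermediate
14 | 2,2-di-tert-butyl-4,7-bis{4-[(tert-butyldimethylsilyl)oxy]phenyl}-1,3,2-benzodioxasilole-5,6-diol | Oc1c(O)c(-c2ccc(O[Si](C)(C)C(C)(C)C)cc2)c2O[Si](C(C)(C)C)(C(C)(C)C)Oc2c1-c1ccc(O[Si](C)(C)C(C)(C)C)cc1 | intermediate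
15 | 2,2-di-tert-butyl-4,7-bis{4-[(tert-butyldimethylsilyl)oxy]phenyl}-1,3,2-benzodioxasilole-5,6-diyl bis{3-[(2S,3S)-3-methyloxiran-2-yl]prop-2-ynoate} | C[C@@H]1O[C@H]1C#CC(=O)Oc1c(OC(=O)C#C[C@@H]2O[C@H]2C)c(-c2ccc(O[Si](C)(C)C(C)(C)C)cc2)c2O[Si](C(C)(C)C)(C(C)(C)C)Oc2c1-c1ccc(O[Si](C)(C)C(C)(C)C)cc1 | intermediate
16 | 2,2-di-tert-butyl-4,7-bis{4-[(tert-butyldimethylsilyl)oxy]phenyl}-1,3,2-benzodioxasilole-5,6-diyl bis{(2Z)-3-[(2S,3S)-3-methyloxiran-2-yl]prop-2-enoate} | C[C@@H]1O[C@H]1/C=C\C(=O)Oc1c(OC(=O)/C=C\[C@@H]2O[C@H]2C)c(-c2ccc(O[Si](C)(C)C(C)(C)C)cc2)c2O[Si](C(C)(C)C)(C(C)(C)C)Oc2c1-c1ccc(O[Si](C)(C)C(C)(C)C)cc1 | intermediate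
17 | 4,4'',5',6'-tetrahydroxy-[1,1':4',1''-terphenyl]-2',3'-diyl bis{(2Z)-3-[(2S,3S)-3-methyloxiran-2-yl]prop-2-enoate} | C[C@@H]1O[C@H]1/C=C\C(=O)Oc1c(OC(=O)/C=C\[C@@H]2O[C@H]2C)c(-c2ccc(O)cc2)c(O)c(O)c1-c1ccc(O)cc1 | target

## Count and risk

Total step count: 10. Longest linear sequence: 7 steps (8 → 17, steps 4–10); the acid branch (steps 1–3) joins at step 8.

The three steps most likely to fail, in route order (step 7 is the least certain):

Step 2. Lithiated methyl propiolate is thermally fragile, the aldehyde solution may carry hemiacetal, and the anti selectivity could fall short. The fallback sets out from compound 2 and comes back to the route at compound 7 (through 6). Aldehyde 2 is instead treated with the robust lithium (trimethylsilyl)acetylide (THF, −78 °C), the kind of addition for which anti selectivity with α-chloroaldehydes is established, giving (3S,4R)-4-chloro-1-(trimethylsilyl)pent-1-yn-3-ol F1. K2CO3 in MeOH removes the silyl group and closes the oxirane to (2S,3S)-2-ethynyl-3-methyloxirane F2. F2 is lithiated with n-BuLi and carboxylated with CO2 to lithium salt 6, which the KHSO4 work-up of step 3 turns into 7. The carboxyl carbon is thus brought in last as an electrophile and no ester-bearing acetylide is needed.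

Step 7. The bridging silylation has no precedent on a dihydroxyquinone; oligomeric para-quinoid silyl ethers, or hydrolysis during the dithionite wash, could win. The fallback sets out from compound 12 and comes back at compound 14. Quinone 12 is first reduced (Na2S2O4, EtOAc/H2O) to 3,6-bis{4-[(tert-butyldimethylsilyl)oxy]phenyl}benzene-1,2,4,5-tetrol F3. F3 is then treated under high dilution with 1.0 equiv t-Bu2Si(OTf)2 and 2,6-lutidine. This is ordinary catechol silylene formation and gives 14 statistically (about 40–50 %), with unreacted F3 recovered and resubmitted.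

Step 9. A double semihydrogenation on the most advanced intermediate risks over-reduction and palladium-mediated opening of the newly formed vinyl oxiranes. The fallback sets out from compound 7 and comes back at compound 16. Acid 7 is neutralised with NaHCO3 and semihydrogenated at this small-molecule stage (Pd/CaCO3 poisoned with Pb(OAc)2, quinoline, MeOH) to sodium (2Z)-3-[(2S,3S)-3-methyloxiran-2-yl]prop-2-enoate F4; the salt is used because the free Z-acid would be prone to lactonisation. F4 is activated with 2,4,6-trichlorobenzoyl chloride as (2Z)-3-[(2S,3S)-3-methyloxiran-2-yl]prop-2-enoic 2,4,6-trichlorobenzoic anhydride F5. F5 is coupled with catechol 14 (Et3N, catalytic DMAP, toluene, 0 °C) to give 16 directly, so the Z-alkenes are set before esterification.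

## Further compounds

F1 | step 2 | (3S,4R)-4-chloro-1-(trimethylsilyl)pent-1-yn-3-ol | C[C@@H](Cl)[C@@H](O)C#C[Si](C)(C)C
F2 | step 2 | (2S,3S)-2-ethynyl-3-methyloxirane | C[C@@H]1O[C@H]1C#C
F3 | step 7 | 3,6-bis{4-[(tert-butyldimethylsilyl)oxy]phenyl}benzene-1,2,4,5-tetrol | Oc1c(O)c(-c2ccc(O[Si](C)(C)C(C)(C)C)cc2)c(O)c(O)c1-c1ccc(O[Si](C)(C)C(C)(C)C)cc1
F4 | step 9 | sodium (2Z)-3-[(2S,3S)-3-methyloxiran-2-yl]prop-2-enoate | C[C@@H]1O[C@H]1/C=C\C(=O)[O-].[Na+]
F5 | step 9 | (2Z)-3-[(2S,3S)-3-methyloxiran-2-yl]prop-2-enoic 2,4,6-trichlorobenzoic anhydride | C[C@@H]1O[C@H]1/C=C\C(=O)OC(=O)c1c(Cl)cc(Cl)cc1Cl
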